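Follow the share of target in target plus isomer of the product as a clock, and leave the yields aside.

| flask | starting material | reagent | protic impurity | remark | time |
|---|---|---|---|---|---|
| Saturday's | 0.050 M | 0.19 M | 0.025 M | run made earlier |  |
| Sunday's | 0.050 M | 0.41 M | 0.025 M | run made earlier |  |
| Friday's | 0.050 M | 0.89 M | 0.025 M | run made earlier |  |
| Thursday's | 0.050 M | 0.20 M | 0.013 M | run made earlier |  |
| south-west | 0.050 M | 0.200 M | 0.0250 M |  | 40 h |
| north-west | 0.050 M | 0.800 M | 0.00600 M |  | 40 h |

| run | time / h | target / % | isomer of the product / % | starting material / % |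
|---|---|---|---|---|
| Saturday's | 1.50 | 16.7 | 5.9 | 34.8 |
| Saturday's | 3.00 | 23.8 | 8.0 | 21.3 |
| Saturday's | 6.00 | 30.5 | 9.2 | 10.3 |
| Saturday's | 10.0 | 35.5 | 9.4 | 5.9 |
| Saturday's | 20.0 | 37.3 | 9.4 | 4.0 |
| Sunday's | 4.00 | 39.0 | 12.3 | 4.9 |
| Sunday's | 8.00 | 40.7 | 11.4 | 1.7 |
| Sunday's | 12.0 | 40.9 | 10.1 | 2.3 |
| Sunday's | 15.0 | 41.2 | 10.1 | 1.3 |
| Sunday's | 20.0 | 41.1 | 9.7 | 1.4 |
| Friday's | 4.00 | 48.7 | 14.5 | 0.8 |
| Friday's | 8.00 | 48.6 | 15.0 | 0 |
| Friday's | 12.0 | 48.2 | 13.2 | 0.6 |
| Friday's | 15.0 | 47.8 | 11.6 | 0.5 |
| Friday's | 20.0 | 47.5 | 10.6 | 0.8 |
| Thursday's | 4.00 | 36.7 | 11.3 | 26.3 |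
| Thursday's | 8.00 | 47.2 | 14.1 | 11.5 |
| Thursday's | 12.0 | 52.5 | 13.9 | 8.0 |
| Thursday's | 15.0 | 53.5 | 13.9 | 5.7 |
| Thursday's | 20.0 | 54.9 | 13.9 | 5.4 |

(readings scatter by 0.5 percentage points)

- what was read earlier has a scatter of 0.5 percentage points, one standard deviation
- on the list of suspects stand: starting material + reagent <-> isomer of the product; starting material + protic impurity -> quenched substrate; starting material + reagent <-> target

- which of the two ends with the higher share of target in all that became target or isomer of the product ("neither" if they lie within 2 percentage points) (south-west / north-west / neither)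
- share of target in all that became target or isomer of the product, south-west
- share of target in all that became target or isomer of the product, north-west

In the first instants I saw the quench: in Saturday's run at 1.50 h, 42.6% of the charge was missing from the three readings, against the 50.0% that the protic impurity could take. In the middle, target and isomer of the product grew side by side, with the share at 73.9% at that first reading. Then came the crossing from kinetic to thermodynamic control. In Friday's run no reading of starting material lay above 0.8%, yet the isomer of the product fell between its second reading and its last: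

half-life = ln(2) × (20.0 h − 8.00 h) / ln(15.0% / 10.6%) = 24.0 h

I called this the hand-over half-life: the time in which the isomer of the product halved at the pace of those two readings in Friday's run, reckoned as if it fell toward zero. It is a reading between two scattered values, and the isomer of the product has no reason to end at zero, so using it for the share was my working assumption: I let the gap between the share and its end value halve in that same time. On that assumption, two readings of the share in one run gave me an end value and a share at a later time.

Saturday's, for south-west: 73.9% and 79.9%, end value 88.3%, at 40 h 83.6%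

Friday's, nearest in reagent to north-west: 77.1% and 81.8%, end value 89.7%, at 40 h 85.3%

The two of mine differed by 1.7 percentage points, less than the margin of 2 points, so I said neither.

The forecast gave 82.5%, 83% and neither, with the words “The share drifts up slowly with a time constant of about 30 h”; both my figures stood above its numbers.

The flasks gave 83.3% in south-west and 83.6% in north-west, so neither.

    starting material + reagent ⇌ isomer of the product (K = 11.0 M⁻¹, k = 0.360 M⁻¹ h⁻¹)
    starting material + protic impurity → quenched substrate (k = 49.0 M⁻¹ h⁻¹)
    starting material + reagent ⇌ target (K = 78.0 M⁻¹, k = 1.10 M⁻¹ h⁻¹)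

In south-west the quench ran first: 99.7% of its turnover lay behind it at 20.0 h, with protic impurity at 0.377% of its charge and starting material at 3.31%. After that the isomer of the product went from 9.34% to 7.82% at 40.0 h while target went from 37.5% to 39.1%. The same toward-zero reckoning on those two isomer figures gave 78.0 h, against my 24.0 h from Friday's scattered readings and a half-life of 24.9 h for the slowest mode of south-west. Taking the share of 87.6% at 400 h as the end, the gap of 4.3 points at 40 h, halved every 24.0 h, gave 87.4% for south-west read at 6.0 d, and that reading stood at 87.4%.

The earlier runs and the new flask are simulated for substances that don't exist; noise was put on by code.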